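The vessel is closed and stirred, so what is charged is what there is to work with, and one can ask where a flask must stop before integrating anything.

| flask | substrate | coupling partner | free catalyst | remark | time |
|---|---|---|---|---|---|
| alder | 0.32 M | 1.2 M | 7.5 mM | run made earlier |  |
| oak | 2.1 M | 1.2 M | 7.5 mM | run made earlier |  |
| ash | 1.5 M | 1.2 M | 13 mM | run made earlier |  |
| Monday's | 3.0 M | 1.20 M | 25 mM |  | 5.0 min |
| Saturday's | 1.5 M | 1.20 M | 7.5 mM |  | 5.0 min |
| Sunday's | 2.5 M | 1.20 M | 25 mM |  | 5.0 min |
| Thursday's | 0.40 M | 1.20 M | 7.5 mM |  | 5.0 min |

- alder (time / min: product / %): 0.167: 12.7; 0.500: 41.9; 0.833: 59.1; 1.33: 78.7; 2.00: 92.5; 2.50: 97.1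
- oak (time / min: product / %): 0.417: 8.0; 0.833: 19.1; 1.33: 24.5; 1.50: 27.3; 2.00: 33.5; 2.50: 35.5
- ash (time / min: product / %): 0.200: 10.1; 0.667: 31.3; 1.33: 47.9; 2.00: 59.8; 2.50: 64.0

(standard deviation of a reading: 1 percentage point)

- the analysis behind the earlier runs scatters by 1 percentage point, standard deviation

- the flasks put in order of amount of product, in percent of the substrate charged, best first, at 5.0 min (Monday's / Saturday's / Sunday's / Thursday's)
- the same order at 15 s (Monday's / Saturday's / Sunday's / Thursday's)
- the amount of product, in percent of the substrate charged of the flask you put first, at 5.0 min
- the amount of product, in percent of the substrate charged of the flask you put last, at 5.0 min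

**What would you divide first?** The rate of product formation by the rate of coupling partner loss, because time then drops out. If each product costs one coupling partner, that ratio is one, and the product cannot pass the coupling partner charged. For Monday's this gives 40.0%. I call [coupling partner]/[substrate] as charged the ceiling; in Monday's, coupling partner is the limiting reagent.

**And the other flasks?** Sunday's has 48.0% and Saturday's 80.0%, so Saturday's ceiling is higher than Sunday's, and Sunday's is higher than Monday's. In Thursday's the ratio is 3.00, so there substrate is the limiting reagent.

**Which run proves one coupling partner per product?** None does. The most product read is in the ash run, 0.960 M, which is less than its 1.2 M of coupling partner. The one-to-one is my assumption, and the readings merely do not contradict it.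

**A ceiling is not an arrival. Does Monday's get there?** The oak run averaged 0.298 M min⁻¹ on 7.5 mM of catalyst. If rate scales with catalyst and does not move with substrate, which I also assume, Monday's needs 1.21 min. The oak readings climb ever more slowly, so that is probably too short, but it is a quarter of the 5.0 min available. Saturday's needs 4.02 min by the same sum, too near 5.0 min for a falling rate, so I hold its ceiling as a bound and not as a forecast. For the order at 15 s I make no use of the ceiling.

The forecast, made from these runs, reads Thursday's > Saturday's > Sunday's > Monday's at 5.0 min and Thursday's > Sunday's > Monday's > Saturday's at 15 s, with 99.8% first and 39.9% last. Its ground is that “1.20 M partner caps product”.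

The flasks give Thursday's > Saturday's > Sunday's > Monday's at 5.0 min and Thursday's > Sunday's > Monday's > Saturday's at 15 s, with 99.9% first and 39.2% last, so the forecast held.

    catalyst intermediate C ⇌ free catalyst + product (K = 3.70 M, k = 16.5 s⁻¹)
    coupling partner + free catalyst → catalyst intermediate A (k = 1.32 M⁻¹ s⁻¹)
    product + catalyst intermediate C → spent catalyst (k = 0.00649 M⁻¹ s⁻¹)
    substrate + catalyst intermediate A ⇌ catalyst intermediate B (K = 13.1 M⁻¹, k = 4.21 M⁻¹ s⁻¹)
    catalyst intermediate B ⇌ by-product + catalyst intermediate C (K = 62.1 M, k = 33.3 s⁻¹)

Monday's stands at 39.2% under its ceiling of 40.0%, with 0.20% of its coupling partner and 60% of its substrate left. The same run with coupling partner held from depleting gives 99.2% instead of 39.2%, so the depletion of coupling partner is the main reason Monday's stops there. Spent catalyst is not the reason: without its formation Monday's gives 39.8%.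

A neighbour of Monday's charged with 0.48 M of coupling partner has a ceiling of 16.0%. Computed, it gives 15.8%, with 0.021% of its coupling partner left.

Readings and results were generated by integration on assumed constants, and the scatter is random.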